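Ring locants follow the target throughout: C1 carries the exocyclic carbon C7, C2 is the vinylic CH, and C3 to C6 carry oxygen.

## Analysis of the target

Target 12, [(3R,4S,5R,6S)-5-(benzoyloxy)-3,4,6-trihydroxycyclohex-1-en-1-yl]methyl benzoate, is a single six-membered carbocycle with one trisubstituted double bond, C1=C2. C1 carries C7 as a benzoyloxymethyl group, C2 is the only ring CH without oxygen, and C3 to C6 each carry an oxygen, of which only O5 is acylated. The four stereocentres are contiguous: O3 is trans to O4, O4 is cis to O5 and O5 is trans to O6, so the two allylic oxygens O3 and O6 lie on one face and the pair O4, O5 on the other. The sensitive points are the benzoates next to free hydroxyls (acyl shifts O5 to O4, O5 to O6 and O7 to O6 under base) and the allylic C–O bonds at C3 and C6, which can ionise under strong acid. Any cyclohexadiene precursor with leaving groups at C3 and C6 is also only one elimination away from a benzene. The synthesis is hard for two reasons: four adjacent oxygenated carbons must be made as one enantiomer, and one acyl group must be placed on O5 alone among four secondary oxygens of similar reactivity, with only mild, non-basic chemistry allowed late. The strategy rests on the C1=C2 double bond bearing C7, with the cis pair O3 and O6 on its two allylic carbons. An alkyne (C1, C2) and an E,E-1,4-dioxygenated butadiene (C3 to C6) produce exactly this pattern in one cycloaddition, and they leave a C4=C5 double bond whose syn-dihydroxylation from the face away from O3 and O6 completes the trans, cis, trans array.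

## Retrosynthetic reasoning

**12 from 11.** The last disconnection puts acetyl groups back on O3 and O6, giving the diacetate 11. These two oxygens come from the diene and stay masked to the end, so that O4 and O5 can be handled while O3 and O6 are blocked. The forward step must cleave two secondary acetates without touching two benzoates and without moving the benzoyl group off O5. Acid-catalysed transesterification meets this, because it discriminates acetate from benzoate and generates no alkoxide.

**11 from 8 and 9, through 10.** The O5–benzoyl bond is cut next. Direct monoacylation of the cis-diol 8 has no clear bias, so both oxygens are first tied to the orthoester carbon of trimethyl orthobenzoate 9 in the cyclic orthoester 10, and its hydrolytic collapse makes the choice. A(1,2) strain between C7 and the acetoxy group on C6 should hold O6 pseudoaxial in the half-chair, which makes O5 axial and O4 equatorial. The collapse of a six-ring hemiorthoester leaves the acyl group on the axial oxygen.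

**8 from 7.** The C4–O and C5–O bonds are cut together, which leads back to the diene 7 and a syn-dihydroxylation of C4=C5. Both allylic acetoxy groups of 7 sit on one face, so the osmium reagent is sent to the other. This sets C4 and C5 by relay from C3 and C6 and needs no further chiral reagent. The forward step must also choose C4=C5 over C1=C2. C1=C2 is trisubstituted and carries one more deactivating allylic acyloxy group.

**7 from 5 and 6; 5 from 4.** The O7–benzoyl bond is cut to the alcohol 5 and benzoyl chloride 6, and 5 is traced to the aldehyde 4 by a carbonyl reduction. At that stage the primary hydroxyl is the only free one, so the first benzoate goes on without any selectivity problem. Reducing the formyl group at once also removes the activation that makes 4 prone to aromatise.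

**4 from 2 and 3.** This is the central cut. The C2–C3 and C1–C6 bonds are broken, giving propynal 2 and the diacetoxydiene 3. These two bonds join the symmetric, doubly oxygenated four-carbon unit to the two-carbon unit that carries C7. Their formation gives the ring, both allylic stereocentres, the C1=C2 double bond at the right oxidation level and the C4=C5 handle in one step. The cis relation of O3 and O6 comes from the E,E geometry of 3. The forward reaction only has to decide which diene terminus bonds to C1, and that decision is left to a chiral boron Lewis acid bound to the formyl oxygen of 2.

**2 from 1.** Propynal 2 does not keep, so it is released just before use from its diethyl acetal 1. The diene 3 is bought.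

## Alternatives that were turned down

**Alternative 1:** The C4–O and C5–O bonds are disconnected back to an arene. In the forward key step, toluene dioxygenase in whole cells adds dioxygen to bromobenzene A1 and gives (1S,2S)-3-bromocyclohexa-3,5-diene-1,2-diol A2, whose diol carbons map onto C4 and C5 with the correct absolute configuration.
- For it: the enzyme delivers essentially one enantiomer, and every later step would be of a known type. On this point it is stronger than the chosen route, whose enantioselective step is unprecedented.
- Against it: A2 contains no C7, and its bromine sits on the carbon that becomes C6, which needs an oxygen and not a carbon substituent. C3 and C6 would have to be oxygenated trans to the diol, C7 attached at C1 by a separate C–C bond formation next to a ketone, and that ketone reduced with facial control. After unmasking the diol, the same O4/O5 differentiation as in the chosen route would remain.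
- Comparison: a fermentation plus roughly ten chemical steps stand against seven, and the ring substituent pattern has to be built around A2 instead of arising in one cycloaddition.

**Alternative 2:** The C4–O bond is disconnected to an alkene of a trans-5,6-dioxygenated dienoate of the isochorismate type, methyl (5S,6S)-5-hydroxy-6-[(4-methoxyphenyl)methoxy]cyclohexa-1,3-diene-1-carboxylate A3. In the forward key step a peracid, hydrogen-bonded to the free C5 hydroxyl, epoxidises C3=C4 on the face of O5 and gives the epoxide A4. Opening A4 at the allylic C3 with inversion then sets O3 trans to O4.
- For it: hydroxyl-directed epoxidation of the more electron-rich distal double bond is reliable. O5 is free and O6 is etherified from the start, so the benzoate can be put on O5 without any regioselection. Here it is clearly stronger than the chosen route, whose orthoester collapse is a prediction.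
- Against it: A3 must first be obtained enantiopure with O5 and O6 already differentiated. The epoxide must open at C3 and not at C4 or in a conjugate sense. The ester has to be reduced to C7–OH before any benzoate is present, and the ether on O6 has to be removed later.
- Comparison: the key step makes one permanent bond and no ring of the target, and about nine to ten steps follow once A3 is in hand. The chosen route offers the whole carbon skeleton and two stereocentres in one step from achiral, purchasable materials.

**Alternative 3:** The C3–O and C6–O bonds are disconnected to a cyclohexa-1,3-diene from the chiral pool. Shikimic acid A5 would be converted into the diene acetonide A6 by esterification, acetonide formation on its cis-diol, elimination of the remaining hydroxyl, ester reduction and benzoylation. In the forward key step singlet oxygen adds across C3 and C6 of A6 from the face opposite the acetonide and gives the endoperoxide A7.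
- For it: C4 and C5 come with the correct absolute configuration from A5, and one known cycloaddition sets O3 and O6 cis to each other and trans to the diol. On absolute stereocontrol and precedent it is stronger than the chosen route.
- Against it: five steps are needed before the key step. The ene reaction at the allylic C7 hydrogens competes with the [4+2] addition, and A7 is base-sensitive. After reduction of the peroxide bond, acetylation of O3 and O6 and removal of the acetonide, the sequence arrives at compound 8 of the chosen route and needs the same two last steps.
- Comparison: it reaches 8 in about nine steps where the chosen route needs five, and it does not avoid the O5 problem. The chosen route accepts the risk of one new enantioselective step in exchange for this brevity.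

Key step: step 2

Assumption: the cation from (S)-α,α-diphenylprolinol is taken to give the (3S,6R) adduct 4; if the sense of induction is the reverse, the catalyst from the (R)-amino alcohol is used and nothing else changes.

## Route

Step 1
Reactants: 1 3,3-diethoxyprop-1-yne
Product: 2 prop-2-ynal (propynal)
Conditions: 2 M aq H2SO4, 25–40 °C, product distilled out through a short column; dried (4 Å MS), kept as a CH2Cl2 solution at −20 °C
Reagents that add atoms: water, O
Why: Acid-catalysed acetal hydrolysis through the oxocarbenium ion; distilling out the volatile aldehyde pulls the equilibrium over and frees it from ethanol and water, both of which would destroy the catalyst of step 2.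

Step 2
Reactants: 2 prop-2-ynal; 3 (1E,3E)-buta-1,3-diene-1,4-diyl diacetate
Product: 4 (3S,6R)-3,6-bis(acetyloxy)cyclohexa-1,4-diene-1-carbaldehyde
Conditions: B-(o-tolyl)oxazaborolidine from (S)-α,α-diphenylprolinol and o-tolylboronic acid (20 mol%), HN(SO2CF3)2 (17 mol%), 2 (1.5 equiv), CH2Cl2, −78 → −40 °C; cold filtration through silica, no base; used at once
Reagents that add atoms: none
Why: Proposed new method: the oxazaborolidinium cation binds the formyl oxygen of 2 on the lone pair anti to the alkyne, lowers the LUMO of the conjugated π bond and lets it add in one concerted, suprafacial [4π+2π] step to the s-cis form of 3, forming the C2–C3 and C1–C6 bonds. The closest known reaction types are the chiral boron Lewis acid catalysed Diels–Alder reactions of acetylenic aldehydes and ketones with simple hydrocarbon dienes and the thermal cycloaddition of 3 to acetylenic dienophiles; their enantioselective combination has not been shown. The six-membered ring is closed by the cycloaddition itself, both σ bonds forming on the same face of the diene. C3 and C6 are created together, and their cis relation follows from the E,E geometry of 3 (both acetoxy groups outside) and is independent of the catalyst. Their absolute configuration is controlled by the catalyst alone: one phenyl group of the diphenylcarbinol unit shields one face of the bound ynal and the boron-bound oxygen is expected to point away from the diene, which together decide which diene terminus bonds to C1. An alkyne has no endo or exo outcome and 3 is symmetric, so there is no regio- or diastereoselectivity to control and enantioselectivity is the one selectivity needed. A second cycloaddition on 4 is not expected because its α,β-disubstituted enal is a far poorer dienophile than 2, and aromatisation by loss of acetic acid is held back by the low temperature, the slight deficit of HN(SO2CF3)2 and the base-free work-up.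

Step 3
Reactants: 4 (3S,6R)-3,6-bis(acetyloxy)cyclohexa-1,4-diene-1-carbaldehyde
Product: 5 [(3S,6R)-3,6-bis(acetyloxy)cyclohexa-1,4-dien-1-yl]methanol
Conditions: NaBH4, CeCl3·7H2O, MeOH–CH2Cl2, −78 °C; sat. aq NH4Cl at −78 °C
Reagents that add atoms: none
Why: Luche reduction: the cerium-modified borohydride adds 1,2 to the enal, and the weakly acidic medium at −78 °C offers no base that could abstract H3 and start aromatisation or move the acetyl group from O6 to O7. No stereocentre is formed or touched.

Step 4
Reactants: 5 [(3S,6R)-3,6-bis(acetyloxy)cyclohexa-1,4-dien-1-yl]methanol; 6 benzoyl chloride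
Product: 7 [(3S,6R)-3,6-bis(acetyloxy)cyclohexa-1,4-dien-1-yl]methyl benzoate
Conditions: BzCl, pyridine, CH2Cl2, −20 → 0 °C
Reagents that add atoms: benzoyl chloride (6), O=C(Cl)c1ccccc1
Why: Esterification of the only free hydroxyl, a primary allylic alcohol, through the N-benzoylpyridinium ion; pyridine at 0 °C or below is too weak a base to remove the doubly allylic hydrogens at C3 and C6.

Step 5
Reactants: 7 [(3S,6R)-3,6-bis(acetyloxy)cyclohexa-1,4-dien-1-yl]methyl benzoate
Product: 8 [(3R,4R,5S,6S)-3,6-bis(acetyloxy)-4,5-dihydroxycyclohex-1-en-1-yl]methyl benzoate
Conditions: OsO4 (2–5 mol%), NMO (1.05 equiv), acetone–H2O, 0 → 20 °C, stopped at full consumption of 7; aq Na2SO3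
Reagents that add atoms: N-methylmorpholine N-oxide, C[N+]1([O-])CCOCC1; water, O (both oxygens are passed on through OsO4, O=[Os](=O)(=O)=O)
Why: Catalytic syn-dihydroxylation by concerted [3+2] addition of OsO4 and hydrolysis of the osmate. The reagent approaches anti to the two cis allylic acetoxy groups, so O4 and O5 end cis to each other and trans to O3 and O6, and C4 and C5 are set by relay from C3 and C6. C4=C5 should be preferred because it is cis-disubstituted and less hindered, while C1=C2 is trisubstituted and flanked by three acyloxy-bearing allylic carbons.

Step 6
Reactants: 8 [(3R,4R,5S,6S)-3,6-bis(acetyloxy)-4,5-dihydroxycyclohex-1-en-1-yl]methyl benzoate; 9 trimethyl orthobenzoate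
Product: 11 [(3R,4S,5S,6S)-3,6-bis(acetyloxy)-5-(benzoyloxy)-4-hydroxycyclohex-1-en-1-yl]methyl benzoate, via cyclic 4,5-orthobenzoate 10 (not isolated)
Conditions: PhC(OMe)3 (1.5 equiv), CSA (5 mol%), MeCN, 25 °C; then 80% aq AcOH, 0 → 20 °C
Reagents that add atoms: trimethyl orthobenzoate (9), COC(OC)(OC)c1ccccc1; water, O
Why: Acid-catalysed orthoester exchange ties the cis-diol into a 2-methoxy-2-phenyl-1,3-dioxolane, and aqueous acid converts it through the dioxolan-2-ylium ion into the hemiorthoester, which collapses kinetically to the axial ester and the equatorial alcohol (orthoester hydrolysis). A(1,2) strain between C7 and the acetoxy group on C6 should hold O6 pseudoaxial and hence O5 axial, so the benzoyl group should stay on O5. No stereocentre is touched.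

Step 7
Reactants: 11 [(3R,4S,5S,6S)-3,6-bis(acetyloxy)-5-(benzoyloxy)-4-hydroxycyclohex-1-en-1-yl]methyl benzoate
Product: 12 [(3R,4S,5R,6S)-5-(benzoyloxy)-3,4,6-trihydroxycyclohex-1-en-1-yl]methyl benzoate
Conditions: HCl (1.25 M in MeOH, cat.), MeOH–CH2Cl2, 0 → 20 °C; solid NaHCO3
Reagents that add atoms: none
Why: Acid-catalysed transesterification at the acyl carbon: acetates are methanolysed much faster than the conjugated and bulkier benzoates, and no alkoxide is present to drive the benzoyl group from O5 to O4 or O6. The ring C–O bonds are not broken, so all four stereocentres are kept.

## Compound list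

1 | 3,3-diethoxyprop-1-yne | CCOC(OCC)C#C | starting material
2 | prop-2-ynal | C#CC=O | intermediate
3 | (1E,3E)-buta-1,3-diene-1,4-diyl diacetate | CC(=O)O/C=C/C=C/OC(C)=O | starting material
4 | (3S,6R)-3,6-bis(acetyloxy)cyclohexa-1,4-diene-1-carbaldehyde | O=CC1=C[C@@H](OC(C)=O)C=C[C@H]1OC(C)=O | intermediate
5 | [(3S,6R)-3,6-bis(acetyloxy)cyclohexa-1,4-dien-1-yl]methanol | OCC1=C[C@@H](OC(C)=O)C=C[C@H]1OC(C)=O | intermediate
6 | benzoyl chloride | O=C(Cl)c1ccccc1 | starting material
7 | [(3S,6R)-3,6-bis(acetyloxy)cyclohexa-1,4-dien-1-yl]methyl benzoate | O=C(OCC1=C[C@@H](OC(C)=O)C=C[C@H]1OC(C)=O)c1ccccc1 | intermediate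
8 | [(3R,4R,5S,6S)-3,6-bis(acetyloxy)-4,5-dihydroxycyclohex-1-en-1-yl]methyl benzoate | O=C(OCC1=C[C@@H](OC(C)=O)[C@H](O)[C@H](O)[C@H]1OC(C)=O)c1ccccc1 | intermediate
9 | trimethyl orthobenzoate | COC(OC)(OC)c1ccccc1 | starting material
10 | [(3R,4S,5R,6S)-3,6-bis(acetyloxy)-4,5-[methoxy(phenyl)methylenedioxy]cyclohex-1-en-1-yl]methyl benzoate (cis-fused 2-methoxy-2-phenyl-1,3-dioxolane on O4 and O5, both epimers at the orthoester carbon) | O=C(OCC1=C[C@@H](OC(C)=O)[C@@H]2OC(OC)(c3ccccc3)O[C@@H]2[C@H]1OC(C)=O)c1ccccc1 | intermediate (not isolated)
11 | [(3R,4S,5S,6S)-3,6-bis(acetyloxy)-5-(benzoyloxy)-4-hydroxycyclohex-1-en-1-yl]methyl benzoate | O=C(OCC1=C[C@@H](OC(C)=O)[C@H](O)[C@H](OC(=O)c2ccccc2)[C@H]1OC(C)=O)c1ccccc1 | intermediate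
12 | [(3R,4S,5R,6S)-5-(benzoyloxy)-3,4,6-trihydroxycyclohex-1-en-1-yl]methyl benzoate | O=C(OCC1=C[C@@H](O)[C@H](O)[C@H](OC(=O)c2ccccc2)[C@H]1O)c1ccccc1 | target

## Step count and least certain steps

Total step count: 7. Longest linear sequence: 7 steps (1 to 12).

**Step 2 (key step, proposed new method).**
- Risk: poor enantiofacial discrimination is the most likely failure. Both the shielded face of the bound ynal and the orientation of the diene relative to the boron-bound carbonyl must be fixed, and the opposite orientation on the same face gives the other enantiomer.
- Risk: the acidic catalyst may ionise an enol or bis-allylic acetate, which leads to aromatisation. The four ester carbonyls may also slow turnover by competing for boron.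
- Fallback: it sets out from 2 and 3 and returns at 7. The two are heated without catalyst (toluene, 45–50 °C, BHT, dark), a cycloaddition type known for this diene with acetylenic dienophiles. This should give the racemic cis adduct, (3RS,6SR)-3,6-bis(acetyloxy)cyclohexa-1,4-diene-1-carbaldehyde F1. It is reduced as in step 3 to the racemic alcohol [(3RS,6SR)-3,6-bis(acetyloxy)cyclohexa-1,4-dien-1-yl]methanol F2 and benzoylated as in step 4 to the racemic benzoate [(3RS,6SR)-3,6-bis(acetyloxy)cyclohexa-1,4-dien-1-yl]methyl benzoate F3. Preparative chromatography on a chiral stationary phase (amylose tris(3,5-dimethylphenylcarbamate)) then separates 7 from its enantiomer, [(3R,6S)-3,6-bis(acetyloxy)cyclohexa-1,4-dien-1-yl]methyl benzoate F4, which is discarded. Half of the material is lost, but the route no longer depends on asymmetric induction.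

**Step 5.**
- Risk: competing osmylation of the trisubstituted C1=C2 bond, and over-oxidation of the product. The electronic advantage of C4=C5 is only one allylic acyloxy group, and the steric advantage is moderate.
- Fallback: it sets out from 4 and returns at 8, with reduction and oxidation exchanged. In 4 the C1=C2 bond is conjugated with the formyl group and is a poor partner for electrophilic OsO4. Dihydroxylation (OsO4 cat., NMO, citric acid, t-BuOH–H2O, 0 °C) can then only take place at C4=C5 and should give (3R,4R,5S,6S)-3,6-bis(acetyloxy)-4,5-dihydroxycyclohex-1-ene-1-carbaldehyde F5. Luche reduction gives the triol [(3R,4R,5S,6S)-3,6-bis(acetyloxy)-4,5-dihydroxycyclohex-1-en-1-yl]methanol F6, whose primary hydroxyl is benzoylated selectively (6, 2,4,6-collidine, CH2Cl2, −40 °C) to 8. The price is a longer exposure of the sensitive aldehyde and a selective acylation in place of an unambiguous one.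

**Step 6.**
- Risk: collapse of the hemiorthoester toward the O4 ester if the reacting half-chair is not the one predicted, and equilibration of the benzoyl group between the cis oxygens O4 and O5 in the acidic medium.
- Fallback: it sets out from 8 and returns at 11, and makes no new compound (F0). Diphenylborinic acid catalysis (Ph2BOCH2CH2NH2 10 mol%, 6, i-Pr2NEt, MeCN, 20 °C) acylates the equatorial oxygen of a cis-diol through a tetracoordinate borinate. It is the complement of the orthoester collapse: if that collapse leaves the acyl group on O4 because O5 is equatorial, this method should acylate O5.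

**Step 7.**
- Risk: acid-promoted migration of the benzoyl group from O5 to the cis neighbour O4, partial methanolysis of a benzoate, or solvolysis at the allylic C3 and C6 positions through ionisation.
- Fallback: it sets out from 11 and returns at 12, and makes no new compound (F0). Lipase-catalysed alcoholysis at neutral pH (immobilised Candida antarctica lipase B, n-BuOH, MTBE, 30 °C) removes acetates, which are good lipase substrates, and leaves benzoates, which are poor ones. It works without acid or base, so neither migration nor ionisation has a driving force.

## Further compounds

F1 | step 2 | racemic (3RS,6SR)-3,6-bis(acetyloxy)cyclohexa-1,4-diene-1-carbaldehyde (1:1 mixture of 4 and its enantiomer) | O=CC1=C[C@@H](OC(C)=O)C=C[C@H]1OC(C)=O.O=CC1=C[C@H](OC(C)=O)C=C[C@@H]1OC(C)=O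
F2 | step 2 | racemic [(3RS,6SR)-3,6-bis(acetyloxy)cyclohexa-1,4-dien-1-yl]methanol (1:1 mixture of 5 and its enantiomer) | OCC1=C[C@@H](OC(C)=O)C=C[C@H]1OC(C)=O.OCC1=C[C@H](OC(C)=O)C=C[C@@H]1OC(C)=O
F3 | step 2 | racemic [(3RS,6SR)-3,6-bis(acetyloxy)cyclohexa-1,4-dien-1-yl]methyl benzoate (1:1 mixture of 7 and its enantiomer) | O=C(OCC1=C[C@@H](OC(C)=O)C=C[C@H]1OC(C)=O)c1ccccc1.O=C(OCC1=C[C@H](OC(C)=O)C=C[C@@H]1OC(C)=O)c1ccccc1
F4 | step 2 | [(3R,6S)-3,6-bis(acetyloxy)cyclohexa-1,4-dien-1-yl]methyl benzoate (enantiomer of 7) | O=C(OCC1=C[C@H](OC(C)=O)C=C[C@@H]1OC(C)=O)c1ccccc1
F5 | step 5 | (3R,4R,5S,6S)-3,6-bis(acetyloxy)-4,5-dihydroxycyclohex-1-ene-1-carbaldehyde | O=CC1=C[C@@H](OC(C)=O)[C@H](O)[C@H](O)[C@H]1OC(C)=O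
F6 | step 5 | [(3R,4R,5S,6S)-3,6-bis(acetyloxy)-4,5-dihydroxycyclohex-1-en-1-yl]methanol | OCC1=C[C@@H](OC(C)=O)[C@H](O)[C@H](O)[C@H]1OC(C)=O
F0 | step 6 | none | none
F0 | step 7 | none | none
A1 | alternative 1 | bromobenzene | Brc1ccccc1
A2 | alternative 1 | (1S,2S)-3-bromocyclohexa-3,5-diene-1,2-diol | BrC1=CC=C[C@H](O)[C@@H]1O
A3 | alternative 2 | methyl (5S,6S)-5-hydroxy-6-[(4-methoxyphenyl)methoxy]cyclohexa-1,3-diene-1-carboxylate | COC(=O)C1=CC=C[C@H](O)[C@H]1OCc1ccc(OC)cc1
A4 | alternative 2 | methyl 3,4-epoxy-5-hydroxy-6-[(4-methoxyphenyl)methoxy]cyclohex-1-ene-1-carboxylate, oxirane cis to the C5 hydroxyl (target numbering) | COC(=O)C1=C[C@@H]2O[C@@H]2[C@H](O)[C@H]1OCc1ccc(OC)cc1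
A5 | alternative 3 | shikimic acid, (3R,4S,5R)-3,4,5-trihydroxycyclohex-1-ene-1-carboxylic acid | OC(=O)C1=C[C@@H](O)[C@@H](O)[C@H](O)C1
A6 | alternative 3 | [4,5-(isopropylidenedioxy)cyclohexa-1(6),2-dien-1-yl]methyl benzoate, cis acetonide with C4 and C5 as in the target (target numbering) | O=C(OCC1=C[C@H]2OC(C)(C)O[C@H]2C=C1)c1ccccc1
A7 | alternative 3 | 3,6-epidioxy-4,5-(isopropylidenedioxy)cyclohex-1-en-1-ylmethyl benzoate, peroxide bridge anti to the acetonide (target numbering) | O=C(OCC1=C[C@@H]3[C@@H]2OC(C)(C)O[C@@H]2[C@H]1OO3)c1ccccc1
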